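All runs come from a simulation for substances that don't exist, and the scatter is random.

In 12 min, or a mean residence time of that length, four set-ups handle one charge and are judged by the share of target.

| flask | starting material | second substrate | coupling partner | free catalyst | remark | time |
|---|---|---|---|---|---|---|
| beta | 0.30 M | 0.15 M | 0.15 M | 0.60 mM | run made earlier |  |
| epsilon | 0.30 M | 0.15 M | 0.15 M | 0.90 mM | run made earlier |  |
| maple | 0.30 M (fed, over 12.0 min) | 0.150 M | 0.150 M | 0.60 mM | all but starting material at the start; starting material goes in evenly over 12.0 min, the run ends at 12 min | 12 min |
| cedar | 0.30 M | 0.150 M | 0.150 M | 0.60 mM | everything together in a closed stirred flask, run for 12 min | 12 min |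
| oak | 0.30 M | 0.150 M | 0.150 M (fed, over 12.0 min) | 0.60 mM | all but coupling partner at the start; coupling partner goes in evenly over 12.0 min, the run ends at 12 min | 12 min |
| alder | 0.30 M | 0.150 M | 0.150 M | 0.60 mM | one stirred flow tank at steady state, fed with the mixture as stated, mean residence time 12 min |  |

| run | time / min | target / % | uncatalysed product / % | starting material / % |
|---|---|---|---|---|
| beta | 0.500 | 5 | 20 | 79 |
| beta | 1.00 | 9 | 25 | 66 |
| beta | 1.50 | 8 | 28 | 68 |
| beta | 2.50 | 8 | 30 | 62 |
| beta | 4.00 | 6 | 28 | 63 |
| beta | 8.00 | 6 | 28 | 64 |
| epsilon | 0.167 | 4 | 7 | 88 |
| epsilon | 0.500 | 6 | 15 | 75 |
| epsilon | 0.833 | 7 | 21 | 69 |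
| epsilon | 1.33 | 10 | 25 | 67 |
| epsilon | 2.00 | 10 | 25 | 69 |
| epsilon | 2.50 | 7 | 24 | 65 |

(readings scatter by 2 percentage points)

- the stated concentrations are those of everything mixed, before any reaction; amounts are the same in each set-up
- the feed brings no volume worth counting
- the earlier runs were made in a closed, stirred flask

- the set-up with the highest share of target in all that became target or uncatalysed product, at the outlet or at the end ("none" if the first two lie within 2 percentage points) (maple / cedar / oak / alder / none)
- share of target in all that became target or uncatalysed product, at the outlet or at the end, maple
- share of target in all that became target or uncatalysed product, at the outlet or at the end, cedar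
- share of target in all that became target or uncatalysed product, at the outlet or at the end, oak
- share of target in all that became target or uncatalysed product, at the outlet or at the end, alder

By 2.50 min the beta run has stopped rising: target and uncatalysed product together hold about 35.5% of the starting material charged, while 64% stands unused at 8.00 min. Coupling partner, charged at 0.150 M against 0.30 M of starting material, is the likely limiting reagent. Read as one exponential, the 25.0% reached at 0.500 min gives a rise time of 0.410 min. Target's share of the plateau reads 19.7%, and this reckoning takes that reading for cedar, which repeats the charge and vessel of beta.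

Turned round, the question is what a tie needs. For maple to match cedar, the ratio of target to uncatalysed product must hold whatever [starting material] is, so both routes need the same order in it. Dosing time divided by rise time, 29.2, is the dose number, the count of rise times that the feed lasts. If the rise time holds in maple, [starting material] there stands near 0.0103 M after one rise time. The beta readings test the ratio over a fall in [starting material] by a factor of only 1.56, so a tie asks for equal orders across a far wider range. This reckoning therefore leaves the orders, and with them the ranking of maple, open.

The forecast names none as best, with 20% for maple, 20% for cedar, 20% for oak and 20% for alder, on the ground: “Feeding or back-mixing should change yield, not share”.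

Maple gives 52.2%, the highest share, against 18.7% in cedar, 15.8% in oak and 18.1% in alder. Target in maple is 2.28% of the starting material charged, less than the 6.57% in cedar.

    second substrate + free catalyst ⇌ catalyst intermediate B (K = 29.0 M⁻¹, k = 53.0 M⁻¹ s⁻¹)
    starting material + free catalyst ⇌ catalyst intermediate A (K = 32.0 M⁻¹, k = 560 M⁻¹ s⁻¹)
    coupling partner + catalyst intermediate B → free catalyst + second product (k = 360 M⁻¹ s⁻¹)
    coupling partner + catalyst intermediate A → free catalyst + target (k = 7.50 M⁻¹ s⁻¹)
    starting material + coupling partner → uncatalysed product (k = 0.0680 M⁻¹ s⁻¹)

With the dose of maple delivered over 1.20 min, the dose number falls to 2.92 and the share to 27.2%.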